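The earlier runs and the new flask are calculated with made-up constants; scatter was added.

In a one-step world with substrate and reagent charged alike, target follows a single curve against catalyst-hours, X, the catalyst charged times the hours run (a normalised time axis), and I read that curve in powers of ten.

| setting | red | green | Friday's | Tuesday's |
|---|---|---|---|---|
| substrate | 26 mM | 26 mM | 26 mM | 26 mM |
| reagent | 52 mM | 52 mM | 52.0 mM | 52.0 mM |
| catalyst | 0.25 mM | 0.93 mM | 0.40 mM | 1.3 mM |
| remark | run made earlier | run made earlier |  |  |
| time |  |  | 2.5 h | 10 h |

| run | time / h | target / % |
|---|---|---|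
| red | 1.33 | 8.3 |
| red | 3.00 | 16.5 |
| red | 4.00 | 19.1 |
| red | 6.00 | 23.0 |
| red | 8.00 | 24.6 |
| red | 10.0 | 25.1 |
| green | 0.500 | 12.6 |
| green | 1.50 | 27.8 |
| green | 3.00 | 34.3 |
| green | 4.00 | 35.7 |
| green | 6.00 | 34.8 |
| green | 8.00 | 34.1 |
| green | 10.0 | 30.5 |

(scatter of a reading: 1 percentage point)

1. the flask that ends with the higher amount of target, in percent of the substrate charged, or "neither" when 2 percentage points or less lies between them (Friday's / Tuesday's / neither)
2. final target, as a percentage of the substrate charged, in Friday's
3. final target, as a percentage of the substrate charged, in Tuesday's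

- what was read earlier has a scatter of 1 percentage point, one standard deviation

The red, green, Friday's and Tuesday's flasks share 26 mM of substrate and 52.0 mM of reagent, so I applied no correction for those two. In the one-step world catalyst and time count equally, through X. Doubling X in the red run, from 3.00 h to 6.00 h, added 6.5 percentage points against a scatter of 1 point, so both must be known well.

Friday's has X = 3.60 M·s. The red run reached that X at 4.00 h with 19.1%. The green run reached it at 1.08 h, with about 21.3% by interpolation, higher than red, so I treated the single curve as approximate. Friday's catalyst lies 0.358 of the way from red to green on the log scale, which gave me 19.9%. Tuesday's has X = 46.8 M·s, 0.145 of a power of ten past the green run's last reading, 30.5%, taken at the same 10 h. I committed to that reading, which puts Tuesday's ahead by 11 points, beyond the margin of 2 points.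

The forecast gave 19% for Friday's, below mine, and 32.5% for Tuesday's, above mine, and said “Tuesday's is clearly higher”.

The flasks gave 20.8% for Friday's and 31.6% for Tuesday's, so Tuesday's it is.

    substrate + reagent + catalyst ⇌ target + catalyst, rate k1*[substrate]*[reagent]*[catalyst] forward; the back reaction follows from the equilibrium constant (K = 22.0 M⁻¹, k = 110 M⁻² min⁻¹)
    substrate + reagent → uncatalysed product (k = 0.0280 M⁻¹ min⁻¹)

Neither flask has come to rest. Left to 25.0 h, Friday's reads 19.7% of target, against 20.8% at 2.50 h, yet substrate falls from 63.6% to 21.3% and uncatalysed product reaches 58.9%. Left to 100 h, Tuesday's drops to 1.95% of target.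

Friday's flask read at 4.0 h has X = 5.76 M·s, where red and green read about 23.3% and 28.8%, so the same 0.358 gives 25.3%. The computed flask gives 25.9%.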